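**Plan**

1. Numbering used below (germacranolide style): oxolane C1(H)–O–C4(CH3 = C15); C5=C6 is the exocyclic enol‑lactone olefin; butenolide O–C6, C7=C11, C12(=O); C13 = CH2OAc; C8 = ester carbinol; C9 = CH2; C10 = carbinol carrying CH3 (C14).
2. Cuts: C5=C6 and the lactone (back to a furan O/C6/C7/C11/C12, by singlet‑oxygen oxidation and dehydration); the C8 ester and C8–H (back to a C8 ketone); C9–C10 (ring‑closing aldol‑type bond); the furan (ynone C6≡C7–C8(=O)–C9 plus dihydroxyacetone as C11–C13); C7–C8 (acetylide acylation); C1–O (epoxide opening of (R)‑linalool).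
3. Forward order: the oxolane first, then the furan is annulated on its side arm, then the ten‑membered carbocycle is closed between C9 and C10 (giving the 11‑oxabicyclo[6.2.1]undecane core), and the butenolide with its C5=C6 olefin is unveiled last.
4. The feature that allows the ring closure is the aldol retron C8(=O)–C9H2–C10(OH)(CH3). C8 sits on furan carbon C7 and can enolize only toward C9; C10 is an α‑alkoxy methyl ketone on the cis‑2,5‑disubstituted oxolane (both arms on one face, ring oxygen able to chelate); the furan bond C6=C7 serves as the cis‑olefin of the ring.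
5. Helpers: the hydroxyisopropyl group of linalool oxide is the latent C10 acetyl group (dehydration, then oxidative cleavage); a bromide on C9 is the activating group and is consumed in the ring closure; the furan masks the sensitive γ‑alkylidene butenolide.
6. Stereochemistry: C4 is bought with (R)‑linalool; C1 comes from Shi epoxidation and SN2 inversion; C10 (ring closure) and C8 (following reduction) are relayed from C1/C4 by substrate control; the glycidate centre is bought with (R)‑2‑methylglycidol; the (E)‑C5=C6 geometry is imposed by the ring.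

Key step: step 11

Remark: 1,3‑dihydroxyacetone (11) is charged as its commercial dimer, which gives the monomer in solution; (R)‑linalool, (R)‑2‑methylglycidol and the Shi ketone are assumed to be bought in high enantiomeric purity.
Remark: carbons that are created as epimer mixtures and destroyed in the same or the next operation (C11 in 12, C10 in 17, C6 and C12 in 26, C6 in 27 and 28) are left undefined in the SMILES.

**Route**

Step 1
Reactants: 1 (R)-linalool
Product: 3 2-[(2S,5R)-5-ethenyl-5-methyloxolan-2-yl]propan-2-ol, via epoxide 2 (not isolated)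
Conditions: 1,2:4,5-di-O-isopropylidene-β-D-erythro-2,3-hexodiulo-2,6-pyranose (Shi ketone, 30 mol %), KHSO5 (Oxone), K2CO3, Bu4NHSO4, Na2B4O7/Na2EDTA buffer, MeCN/CH2(OMe)2, 0 °C; then crude 2, (+)-10-camphorsulfonic acid (10 mol %), CH2Cl2, 0 °C to rt
Reagents that add atoms: potassium peroxymonosulfate KHSO5 (Oxone), [K+].[O-]S(=O)(=O)OO
Why: Shi epoxidation should attack only the electron‑rich trisubstituted 6,7‑olefin and set the (6R) epoxide under reagent control, after which acid‑promoted 5‑exo opening by the tertiary hydroxyl at the secondary epoxide carbon inverts that centre to (1S) and places vinyl and hydroxyisopropyl cis on the oxolane.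

Step 2
Reactants: 3 2-[(2S,5R)-5-ethenyl-5-methyloxolan-2-yl]propan-2-ol
Product: 5 2-[(2R,5S)-5-(2-hydroxypropan-2-yl)-2-methyloxolan-2-yl]ethan-1-ol, via alkylborane 4 (not isolated)
Conditions: 9-borabicyclo[3.3.1]nonane (9-BBN-H, 2.5 equiv), THF, 0 to 50 °C; then NaOH, H2O2, 0 °C to rt
Reagents that add atoms: hydrogen peroxide, OO
Why: Anti‑Markovnikov hydroboration–oxidation puts boron on the unhindered terminal carbon of the vinyl group on the quaternary centre, and oxidation gives the primary alcohol without touching either stereocentre.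

Step 3
Reactants: 5 2-[(2R,5S)-5-(2-hydroxypropan-2-yl)-2-methyloxolan-2-yl]ethan-1-ol
Product: 6 2-[(2R,5S)-5-(2-hydroxypropan-2-yl)-2-methyloxolan-2-yl]acetaldehyde
Conditions: 2,2,6,6-tetramethylpiperidin-1-oxyl (10 mol %), PhI(OAc)2, CH2Cl2, rt
Reagents that add atoms: none
Why: Oxoammonium‑mediated oxidation is selective for the primary alcohol and stops at the aldehyde, and the tertiary alcohol cannot be oxidized.

Step 4
Reactants: 6 2-[(2R,5S)-5-(2-hydroxypropan-2-yl)-2-methyloxolan-2-yl]acetaldehyde
Product: 7 2-[(2S,5R)-5-methyl-5-(prop-2-yn-1-yl)oxolan-2-yl]propan-2-ol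
Conditions: dimethyl (1-diazo-2-oxopropyl)phosphonate, K2CO3, MeOH, 0 °C to rt
Reagents that add atoms: dimethyl (1-diazo-2-oxopropyl)phosphonate, CC(=O)C(=[N+]=[N-])P(=O)(OC)OC
Why: The Ohira–Bestmann (Seyferth–Gilbert) homologation converts the aldehyde into the terminal alkyne under mild carbonate conditions and adds carbon C7.

Step 5
Reactants: 7 2-[(2S,5R)-5-methyl-5-(prop-2-yn-1-yl)oxolan-2-yl]propan-2-ol
Product: 8 (2R,5S)-2-methyl-5-(prop-1-en-2-yl)-2-(prop-2-yn-1-yl)oxolane
Conditions: Burgess reagent (Et3N+SO2N−CO2Me), toluene, 50 °C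
Reagents that add atoms: none
Why: Burgess dehydration (syn elimination of the sulfamate ester) of the tertiary alcohol should give the isopropenyl group, the latent C10 acetyl group, because loss of one of the six methyl hydrogens is favoured over loss of the single hydrogen on the oxygen‑bearing ring carbon C1, whose configuration is untouched.

Step 6
Reactants: 8 (2R,5S)-2-methyl-5-(prop-1-en-2-yl)-2-(prop-2-yn-1-yl)oxolane
Product: 10 5-[(2R,5S)-2-methyl-5-(prop-1-en-2-yl)oxolan-2-yl]pent-3-yn-2-one, via lithium acetylide 9 (not isolated)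
Conditions: n-BuLi, THF, −78 °C; then MeC(O)N(OMe)Me, −78 to 0 °C; aq. NH4Cl
Reagents that add atoms: N-methoxy-N-methylacetamide, CC(=O)N(C)OC
Why: Acylation of the lithium acetylide with the Weinreb amide stops at the ketone because the chelated tetrahedral intermediate survives until work‑up, and it installs C8 and C9 as an acetyl group on C7.

Step 7
Reactants: 10 5-[(2R,5S)-2-methyl-5-(prop-1-en-2-yl)oxolan-2-yl]pent-3-yn-2-one; 11 1,3-dihydroxypropan-2-one
Product: 13 1-[4-(hydroxymethyl)-2-{[(2R,5S)-2-methyl-5-(prop-1-en-2-yl)oxolan-2-yl]methyl}furan-3-yl]ethan-1-one, via dihydrofuranol 12 (not isolated)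
Conditions: 1,4-diazabicyclo[2.2.2]octane (20 mol %), DMF, rt; then pyridinium p-toluenesulfonate (0.5 equiv), 40 °C
Reagents that add atoms: none
Why: In this tandem oxa‑Michael/intramolecular aldol annulation of an α‑hydroxy ketone with an acetylenic ketone, a hydroxyl of 11 adds to the ynone β‑carbon C6, the allenolate carbon C7 closes 5‑exo onto the ketone carbon of the dihydroxyacetone unit (C11), and acid‑catalysed loss of water from 12 gives the furan with C6 fixed on the ring oxygen and the second arm of symmetric 11 as the C13 hydroxymethyl group.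

Step 8
Reactants: 13 1-[4-(hydroxymethyl)-2-{[(2R,5S)-2-methyl-5-(prop-1-en-2-yl)oxolan-2-yl]methyl}furan-3-yl]ethan-1-one
Product: 14 [4-acetyl-5-{[(2R,5S)-2-methyl-5-(prop-1-en-2-yl)oxolan-2-yl]methyl}furan-3-yl]methyl acetate
Conditions: Ac2O, pyridine, 4-(dimethylamino)pyridine (5 mol %), CH2Cl2, 0 °C
Reagents that add atoms: acetic anhydride, CC(=O)OC(C)=O
Why: Standard acetylation of the only hydroxyl group installs the C13 acetate of the target and prevents hemiketal formation with the neighbouring C8 ketone.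

Step 9
Reactants: 14 [4-acetyl-5-{[(2R,5S)-2-methyl-5-(prop-1-en-2-yl)oxolan-2-yl]methyl}furan-3-yl]methyl acetate
Product: 16 [4-(bromoacetyl)-5-{[(2R,5S)-2-methyl-5-(prop-1-en-2-yl)oxolan-2-yl]methyl}furan-3-yl]methyl acetate, via silyl enol ether 15 (not isolated)
Conditions: Me3SiOTf, Et3N, CH2Cl2, 0 °C; then N-bromosuccinimide, −78 to 0 °C
Reagents that add atoms: N-bromosuccinimide, O=C1CCC(=O)N1Br
Why: Soft enolization of the only enolizable ketone (the C8 acetyl group on furan C7) gives enol ether 15, whose bromination by N‑bromosuccinimide should be far faster than attack on the acyl‑deactivated furan or the isopropenyl group and puts the activating bromide on C9.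

Step 10
Reactants: 16 [4-(bromoacetyl)-5-{[(2R,5S)-2-methyl-5-(prop-1-en-2-yl)oxolan-2-yl]methyl}furan-3-yl]methyl acetate
Product: 18 [5-{[(2R,5S)-5-acetyl-2-methyloxolan-2-yl]methyl}-4-(bromoacetyl)furan-3-yl]methyl acetate, via diol 17 (not isolated)
Conditions: OsO4 (2 mol %), NaIO4, 2,6-lutidine, 1,4-dioxane/H2O 3:1, rt
Reagents that add atoms: osmium tetroxide, O=[Os](=O)(=O)=O (oxygen carrier, regenerated by NaIO4); sodium periodate, [Na+].[O-]I(=O)(=O)=O
Why: In this Lemieux–Johnson cleavage OsO4 should dihydroxylate the isolated 1,1‑disubstituted olefin in preference to the acyl‑deactivated furan and NaIO4 cleaves diol 17 to the C10 methyl ketone, which is thus unveiled only just before the ring closure so that the epimerizable centre C1 never meets base.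

Step 11
Reactants: 18 [5-{[(2R,5S)-5-acetyl-2-methyloxolan-2-yl]methyl}-4-(bromoacetyl)furan-3-yl]methyl acetate
Product: 20 (1S,4R,10R)-13-acetoxy-1,4:6,12-diepoxy-10-hydroxygermacra-6,11-dien-8-one, via samarium enolate 19 (not isolated)
Conditions: syringe-pump addition of 18 to SmI2 (2.5 equiv), THF, −78 °C, final 0.002 M; pH 7 phosphate buffer
Reagents that add atoms: none
Why: Two single‑electron transfers from SmI2 cleave the C9–Br bond and give the trivalent samarium enolate 19 regiospecifically at C8/C9 (the two ketones and the acetate should not be reduced at −78 °C without additives), and this enolate adds to the C10 carbonyl in an aldol step, the closest known reaction type being the SmI2‑promoted intramolecular Reformatsky‑type cyclization of α‑bromo carbonyl compounds onto a remote carbonyl group to give medium and large rings. The new bond closes the ten‑membered carbocycle C1–C10 in a 10‑(enolendo)‑exo‑trig mode and so completes the 11‑oxabicyclo[6.2.1]undecane core, helped by the cis‑2,5‑disubstituted oxolane and the ortho‑fused furan (C6=C7), which already hold most of the ring atoms in a U‑shape. The only new stereocentre, C10, is controlled by C1 and C4: samarium bridges the enolate oxygen, the C10 carbonyl oxygen and the oxolane oxygen, which holds the C=O syn to the ring oxygen, and the tether from C4 can then reach only the carbonyl face turned toward C4, which should give the (10R) alcohol. The step needs a C9‑specific enolate (secured by the bromide, since the C8 ketone on furan C7 has no other enolizable side), intramolecular rather than intermolecular addition (slow addition, high dilution) and no equilibration of the aldolate (low temperature, neutral quench).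

Step 12
Reactants: 20 (1S,4R,10R)-13-acetoxy-1,4:6,12-diepoxy-10-hydroxygermacra-6,11-dien-8-one
Product: 22 (1S,4R,8S,10R)-13-acetoxy-1,4:6,12-diepoxygermacra-6,11-diene-8,10-diol, via borinate chelate 21 (not isolated)
Conditions: Et2BOMe, THF/MeOH 4:1, −78 °C; then NaBH4, −78 °C; aq. NH4Cl, MeOH co-evaporation
Reagents that add atoms: none
Why: In this Narasaka–Prasad reduction the C10 hydroxyl and the C8 carbonyl are tied into the six‑membered boron chelate 21 and external hydride attacks axially, which should give the 1,3‑syn diol and so set C8 as (S) from C10 while the acetate is untouched at −78 °C.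

Step 13
Reactants: 23 [(2R)-2-methyloxiran-2-yl]methanol
Product: 24 (2S)-2-methyloxirane-2-carboxylic acid
Conditions: RuCl3 hydrate (2 mol %), NaIO4, MeCN/EtOAc/H2O, 0 °C to rt; used at once
Reagents that add atoms: sodium periodate, [Na+].[O-]I(=O)(=O)=O (oxygen delivered through RuO4); water, O
Why: RuO4 generated in situ oxidizes the primary alcohol to the carboxylic acid without opening the 2,2‑disubstituted epoxide, whose quaternary stereocentre cannot epimerize (the descriptor changes from R to S only because the priorities change).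

Step 14
Reactants: 22 (1S,4R,8S,10R)-13-acetoxy-1,4:6,12-diepoxygermacra-6,11-diene-8,10-diol; 24 (2S)-2-methyloxirane-2-carboxylic acid
Product: 25 (1S,4R,8S,10R)-13-acetoxy-1,4:6,12-diepoxy-10-hydroxygermacra-6,11-dien-8-yl (2S)-2-methyloxirane-2-carboxylate
Conditions: N,N'-dicyclohexylcarbodiimide, 4-(dimethylamino)pyridine (20 mol %), CH2Cl2, 0 °C to rt
Reagents that add atoms: none
Why: Steglich esterification should acylate only the secondary C8 hydroxyl, the tertiary C10 hydroxyl being too hindered, with retention at C8 and at the glycidate centre.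

Step 15
Reactants: 25 (1S,4R,8S,10R)-13-acetoxy-1,4:6,12-diepoxy-10-hydroxygermacra-6,11-dien-8-yl (2S)-2-methyloxirane-2-carboxylate
Product: 27 (1S,4R,8S,10R)-13-acetoxy-1,4-epoxy-6,10-dihydroxy-8-{[(2S)-2-methyloxiran-2-yl]carbonyloxy}germacr-7(11)-en-12,6-olide, via endoperoxide 26 (not isolated)
Conditions: O2, visible light, 5,10,15,20-tetraphenylporphyrin (1 mol %), iPr2NEt, CH2Cl2, −78 °C, then warm to rt
Reagents that add atoms: dioxygen, O=O
Why: Singlet oxygen adds across C6 and C12 of the furan in a [4+2] cycloaddition and the hindered amine removes the only bridgehead hydrogen of endoperoxide 26 (on C12, Kornblum–DeLaMare fragmentation), so that C12 becomes the lactone carbonyl and C6 the hemiketal carbon of the γ‑hydroxybutenolide.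

Step 16
Reactants: 27 (1S,4R,8S,10R)-13-acetoxy-1,4-epoxy-6,10-dihydroxy-8-{[(2S)-2-methyloxiran-2-yl]carbonyloxy}germacr-7(11)-en-12,6-olide
Product: 29 (1S,4R,5E,8S,10R)-13-acetoxy-1,4-epoxy-10-hydroxy-8-{[(2S)-2-methyloxiran-2-yl]carbonyloxy}germacra-5,7(11)-dien-12,6-olide, via mesylate 28 (not isolated)
Conditions: MeSO2Cl, Et3N, CH2Cl2, −20 to 0 °C
Reagents that add atoms: none
Why: Sulfonylation of the hemiketal hydroxyl and base‑induced elimination toward C5 (the only β‑hydrogens) give the γ‑alkylidene butenolide, and inside the bridged ring only the ring‑cis, that is (E), C5=C6 olefin can form, while the hindered tertiary C10 hydroxyl should not be sulfonylated at this temperature.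

**Compound list**

1 | (R)-linalool, (3R)-3,7-dimethylocta-1,6-dien-3-ol | C=C[C@](C)(O)CCC=C(C)C | starting material
2 | (3R)-5-[(2R)-3,3-dimethyloxiran-2-yl]-3-methylpent-1-en-3-ol | C=C[C@](C)(O)CC[C@H]1OC1(C)C | intermediate (not isolated)
3 | 2-[(2S,5R)-5-ethenyl-5-methyloxolan-2-yl]propan-2-ol (vinyl and hydroxyisopropyl cis) | C=C[C@@]1(C)CC[C@H](O1)C(C)(C)O | intermediate
4 | 9-{2-[5-(2-hydroxypropan-2-yl)-2-methyloxolan-2-yl]ethyl}-9-borabicyclo[3.3.1]nonane, ring carbons configured as in 3 | C1CCC2CCCC1B2CC[C@@]3(C)CC[C@H](O3)C(C)(C)O | intermediate (not isolated)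
5 | 2-[(2R,5S)-5-(2-hydroxypropan-2-yl)-2-methyloxolan-2-yl]ethan-1-ol | OCC[C@@]1(C)CC[C@H](O1)C(C)(C)O | intermediate
6 | 2-[(2R,5S)-5-(2-hydroxypropan-2-yl)-2-methyloxolan-2-yl]acetaldehyde | O=CC[C@@]1(C)CC[C@H](O1)C(C)(C)O | intermediate
7 | 2-[(2S,5R)-5-methyl-5-(prop-2-yn-1-yl)oxolan-2-yl]propan-2-ol | C#CC[C@@]1(C)CC[C@H](O1)C(C)(C)O | intermediate
8 | (2R,5S)-2-methyl-5-(prop-1-en-2-yl)-2-(prop-2-yn-1-yl)oxolane | C#CC[C@@]1(C)CC[C@H](O1)C(C)=C | intermediate
9 | lithium acetylide of 8 | [Li]C#CC[C@@]1(C)CC[C@H](O1)C(C)=C | intermediate (not isolated)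
10 | 5-[(2R,5S)-2-methyl-5-(prop-1-en-2-yl)oxolan-2-yl]pent-3-yn-2-one | CC(=O)C#CC[C@@]1(C)CC[C@H](O1)C(C)=C | intermediate
11 | 1,3-dihydroxypropan-2-one (dihydroxyacetone, charged as dimer) | OCC(=O)CO | starting material
12 | 1-[4-hydroxy-4-(hydroxymethyl)-2-{[(2R,5S)-2-methyl-5-(prop-1-en-2-yl)oxolan-2-yl]methyl}-4,5-dihydrofuran-3-yl]ethan-1-one (both epimers at the carbinol carbon) | CC(=O)C1=C(C[C@@]2(C)CC[C@H](O2)C(C)=C)OCC1(O)CO | intermediate (not isolated)
13 | 1-[4-(hydroxymethyl)-2-{[(2R,5S)-2-methyl-5-(prop-1-en-2-yl)oxolan-2-yl]methyl}furan-3-yl]ethan-1-one | CC(=O)c1c(CO)coc1C[C@@]1(C)CC[C@H](O1)C(C)=C | intermediate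
14 | [4-acetyl-5-{[(2R,5S)-2-methyl-5-(prop-1-en-2-yl)oxolan-2-yl]methyl}furan-3-yl]methyl acetate | CC(=O)OCc1coc(C[C@@]2(C)CC[C@H](O2)C(C)=C)c1C(C)=O | intermediate
15 | [5-{[(2R,5S)-2-methyl-5-(prop-1-en-2-yl)oxolan-2-yl]methyl}-4-{1-[(trimethylsilyl)oxy]ethenyl}furan-3-yl]methyl acetate | CC(=O)OCc1coc(C[C@@]2(C)CC[C@H](O2)C(C)=C)c1C(=C)O[Si](C)(C)C | intermediate (not isolated)
16 | [4-(bromoacetyl)-5-{[(2R,5S)-2-methyl-5-(prop-1-en-2-yl)oxolan-2-yl]methyl}furan-3-yl]methyl acetate | CC(=O)OCc1coc(C[C@@]2(C)CC[C@H](O2)C(C)=C)c1C(=O)CBr | intermediate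
17 | [4-(bromoacetyl)-5-{[(2R,5S)-5-(1,2-dihydroxypropan-2-yl)-2-methyloxolan-2-yl]methyl}furan-3-yl]methyl acetate (both epimers at the new carbinol carbon) | CC(=O)OCc1coc(C[C@@]2(C)CC[C@H](O2)C(C)(O)CO)c1C(=O)CBr | intermediate (not isolated)
18 | [5-{[(2R,5S)-5-acetyl-2-methyloxolan-2-yl]methyl}-4-(bromoacetyl)furan-3-yl]methyl acetate | CC(=O)OCc1coc(C[C@@]2(C)CC[C@H](O2)C(C)=O)c1C(=O)CBr | intermediate
19 | trivalent samarium enolate of 18 (O–SmI2 on C8, C8=C9) | CC(=O)OCc1coc(C[C@@]2(C)CC[C@H](O2)C(C)=O)c1C(=C)O[Sm](I)I | intermediate (not isolated)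
20 | (1S,4R,10R)-13-acetoxy-1,4:6,12-diepoxy-10-hydroxygermacra-6,11-dien-8-one (furan‑fused bicyclic ketol) | CC(=O)OCc1c2c(C[C@@]3(C)CC[C@H](O3)[C@](C)(O)CC2=O)oc1 | intermediate
21 | 10-O-diethylboryl derivative of 20, boron chelated by the C8 carbonyl | CC(=O)OCc1c2c(C[C@@]3(C)CC[C@H](O3)[C@](C)(OB(CC)CC)CC2=O)oc1 | intermediate (not isolated)
22 | (1S,4R,8S,10R)-13-acetoxy-1,4:6,12-diepoxygermacra-6,11-diene-8,10-diol | CC(=O)OCc1c2c(C[C@@]3(C)CC[C@H](O3)[C@](C)(O)C[C@@H]2O)oc1 | intermediate
23 | [(2R)-2-methyloxiran-2-yl]methanol ((R)-2-methylglycidol) | OC[C@]1(C)CO1 | starting material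
24 | (2S)-2-methyloxirane-2-carboxylic acid | OC(=O)[C@]1(C)CO1 | intermediate
25 | (1S,4R,8S,10R)-13-acetoxy-1,4:6,12-diepoxy-10-hydroxygermacra-6,11-dien-8-yl (2S)-2-methyloxirane-2-carboxylate | CC(=O)OCc1c2c(C[C@@]3(C)CC[C@H](O3)[C@](C)(O)C[C@@H]2OC(=O)[C@]2(C)CO2)oc1 | intermediate
26 | C6/C12 endoperoxide of 25 (2,3,7-trioxabicyclo[2.2.1]hept-5-ene unit, both faces) | CC(=O)OCC1=C2C3(C[C@@]4(C)CC[C@H](O4)[C@](C)(O)C[C@@H]2OC(=O)[C@]2(C)CO2)OOC1O3 | intermediate (not isolated)
27 | (1S,4R,8S,10R)-13-acetoxy-1,4-epoxy-6,10-dihydroxy-8-{[(2S)-2-methyloxiran-2-yl]carbonyloxy}germacr-7(11)-en-12,6-olide (C6 epimers) | CC(=O)OCC1=C2C(O)(C[C@@]3(C)CC[C@H](O3)[C@](C)(O)C[C@@H]2OC(=O)[C@]2(C)CO2)OC1=O | intermediate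
28 | 6-O-methanesulfonate of 27 | CC(=O)OCC1=C2C(OS(C)(=O)=O)(C[C@@]3(C)CC[C@H](O3)[C@](C)(O)C[C@@H]2OC(=O)[C@]2(C)CO2)OC1=O | intermediate (not isolated)
29 | (1S,4R,5E,8S,10R)-13-acetoxy-1,4-epoxy-10-hydroxy-8-{[(2S)-2-methyloxiran-2-yl]carbonyloxy}germacra-5,7(11)-dien-12,6-olide (CNP0142137.1) | CC(=O)OCC1=C2/C(=C\[C@@]3(C)CC[C@H](O3)[C@](C)(O)C[C@@H]2OC(=O)[C@]2(C)CO2)OC1=O | target

**Step count and risks**

Total step count: 16. Longest linear sequence: 15 (steps 1–12 and 14–16; step 13 makes the acid used in step 14).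

Steps most likely to fail:

1. Step 11 (ring closure). The samarium enolate may be protonated, or may take a proton from the enolizable C10 ketone, before the C–C bond forms. Electron transfer to the α‑alkoxy C10 ketone may cleave the C1–O bond. Intermolecular aldol addition may compete. Fallback: setting out from 18, reductive silylation with Zn dust and Me3SiCl in MeCN should give the trimethylsilyl enol ether F1, again specifically at C8/C9. A chelating Lewis acid (TiCl4, CH2Cl2, −78 °C, high dilution) then activates the C10 ketone through the oxolane oxygen for an intramolecular Mukaiyama aldol addition, and aqueous work‑up returns to the route at 20.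

2. Step 7 (furan annulation). The amine base may isomerize the ynone to an allenyl or dienyl ketone, or the oxa‑Michael adduct may close in the wrong sense (the carbon next to the ether oxygen onto the C8 carbonyl), giving an isomeric 2‑acylfuran. Fallback: setting out from 8, its lithium acetylide is added to 2,2‑dimethyl‑1,3‑dioxan‑5‑one to give the tertiary propargylic alcohol F2. Aqueous acetic acid removes the acetonide to give the alkynyl triol F3. Iodine and NaHCO3 in MeCN effect 5‑endo‑dig iodocyclization and dehydration to the 3‑iodofuran F4 (iodine on C7; the two hydroxymethyl arms are equivalent, so no regiochemical question arises). Stille coupling with tributyl(1‑ethoxyvinyl)stannane (Pd(PPh3)4) gives the enol ether F5, and mild aqueous acid hydrolyses it to the acetylfuran, rejoining the route at 13.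

3. Step 12 (reduction). Facial selectivity may be poor, because the conformation of the ten‑membered ring rather than the boron chelate may decide which face of the C8 carbonyl is open. Fallback: setting out from 20, intramolecular hydride delivery with Me4NBH(OAc)3 (MeCN/AcOH, −30 °C) is expected to give the 1,3‑anti diol F6 (8R). Mitsunobu esterification of F6 with acid 24 (PPh3, diisopropyl azodicarboxylate, toluene, 0 °C) then forms the ester with inversion at C8 and rejoins the route at 25.

Further compounds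
F1 | step 11 | [5-{[(2R,5S)-5-acetyl-2-methyloxolan-2-yl]methyl}-4-{1-[(trimethylsilyl)oxy]ethenyl}furan-3-yl]methyl acetate | CC(=O)OCc1coc(C[C@@]2(C)CC[C@H](O2)C(C)=O)c1C(=C)O[Si](C)(C)C
F2 | step 7 | 2,2-dimethyl-5-{3-[(2R,5S)-2-methyl-5-(prop-1-en-2-yl)oxolan-2-yl]prop-1-yn-1-yl}-1,3-dioxan-5-ol | CC1(C)OCC(O)(CO1)C#CC[C@@]1(C)CC[C@H](O1)C(C)=C
F3 | step 7 | 2-(hydroxymethyl)-5-[(2R,5S)-2-methyl-5-(prop-1-en-2-yl)oxolan-2-yl]pent-3-yne-1,2-diol | OCC(O)(CO)C#CC[C@@]1(C)CC[C@H](O1)C(C)=C
F4 | step 7 | (4-iodo-5-{[(2R,5S)-2-methyl-5-(prop-1-en-2-yl)oxolan-2-yl]methyl}furan-3-yl)methanol | OCc1coc(C[C@@]2(C)CC[C@H](O2)C(C)=C)c1I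
F5 | step 7 | [4-(1-ethoxyethenyl)-5-{[(2R,5S)-2-methyl-5-(prop-1-en-2-yl)oxolan-2-yl]methyl}furan-3-yl]methanol | CCOC(=C)c1c(CO)coc1C[C@@]1(C)CC[C@H](O1)C(C)=C
F6 | step 12 | (1S,4R,8R,10R)-13-acetoxy-1,4:6,12-diepoxygermacra-6,11-diene-8,10-diol (8-epimer of 22) | CC(=O)OCc1c2c(C[C@@]3(C)CC[C@H](O3)[C@](C)(O)C[C@H]2O)oc1
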